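Retrosynthesis: cut the C8 O–benzyl bond, then O1–C2 and C3=C4 of the pyranone (ketenylidene ylide annulation), which leaves a 2-hydroxybenzophenone.
Cut C4a–C8a of ring A: this ring has oxygen on C5, C7 and C8a in the alternating pattern of a poly-β-carbonyl chain, a further oxygen on C8 and the acyl carbon C4 on C4a, so it is the Claisen product of a seven-carbon keto ester.
In that chain the C5 and C7 oxygens are methyl enol ethers and the C8 oxygen is a benzyl ether, so ring closure frees only O8a.
Cut the chain at C4–C4a (dienoate trienolate + 3,4-dimethoxybenzoic Weinreb amide) and at C7–C8 (benzyloxyacetate enolate + 3-methoxybut-2-enoyl chloride).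
Forward order: C7–C8 bond, O-methylation, C4–C4a bond, ring A, pyranone ring, debenzylation.
The target has no stereocentre; the 4E enol ether comes from the crotonate building block and the C2=C3 geometry is equilibrated in the anion that cyclizes.

Key step: step 6

Remark: 6 and 10 may arise as mixtures of C2=C3 isomers (10 also partly as its C5=C6 enone tautomer); all share one delocalized anion in steps 5 and 6, so only the reactive (2Z,4E) forms are drawn.

Step 1
Reactants: 1 methyl (E)-3-methoxybut-2-enoate
Product: 2 (E)-3-methoxybut-2-enoic acid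
Conditions: 2 M aq NaOH, MeOH, 60 °C; then 2 M HCl to pH 3, 0 °C
Reagents that add atoms: sodium hydroxide, [Na+].[OH-]
Why: Saponification of the ester should proceed without loss of the β-methoxy group or of the E geometry, because the vinylogous carbonate is stable to alkali and the acidification is kept cold and mild.

Step 2
Reactants: 2 (E)-3-methoxybut-2-enoic acid; 3 methyl 2-(benzyloxy)acetate
Product: 5 methyl (4E)-2-(benzyloxy)-5-methoxy-3-oxohex-4-enoate, via (E)-3-methoxybut-2-enoyl chloride 4 (not isolated)
Conditions: (COCl)2, cat. DMF, CH2Cl2, 0 °C to rt, evaporate; crude 4 in THF added to the lithium enolate of 3 (2.1 equiv 3, 2.1 equiv LiN(iPr)2, THF, −78 °C); AcOH, −78 °C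
Reagents that add atoms: none
Why: This is a crossed Claisen acylation of a lithium ester enolate by an acid chloride, in which the second equivalent of enolate takes up the proton of the more acidic β-keto ester and the acetic acid quench spares the β-methoxy enone, whose E geometry is carried over from 1.

Step 3
Reactants: 5 methyl (4E)-2-(benzyloxy)-5-methoxy-3-oxohex-4-enoate
Product: 6 methyl (2Z,4E)-2-(benzyloxy)-3,5-dimethoxyhexa-2,4-dienoate
Conditions: NaH, THF–DMPU (4:1), 0 °C; Me2SO4, 0 °C to rt
Reagents that add atoms: dimethyl sulfate, COS(=O)(=O)OC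
Why: O-Alkylation of a β-keto ester enolate is expected because the sodium enolate is separated from its counterion by DMPU and meets a hard methylating agent, while C-methylation would have to create a quaternary centre at the benzyloxy-bearing C2.

Step 4
Reactants: 7 3,4-dimethoxybenzoyl chloride
Product: 8 N,3,4-trimethoxy-N-methylbenzamide
Conditions: MeNH(OMe)·HCl, Et3N, CH2Cl2, 0 °C to rt
Reagents that add atoms: N,O-dimethylhydroxylamine hydrochloride, CNOC.Cl
Why: Acylation of the amine by the acid chloride in the presence of triethylamine is a routine amide formation and gives the Weinreb amide.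

Step 5
Reactants: 6 methyl (2Z,4E)-2-(benzyloxy)-3,5-dimethoxyhexa-2,4-dienoate; 8 N,3,4-trimethoxy-N-methylbenzamide
Product: 10 methyl (2Z,4E)-2-(benzyloxy)-7-(3,4-dimethoxyphenyl)-3,5-dimethoxy-7-oxohepta-2,4-dienoate, via lithium hemiaminal alkoxide 9 (not isolated)
Conditions: LiN(iPr)2 (1.1 equiv), THF, −78 °C; 8, −78 to −40 °C; AcOH, −78 °C, then pH 7 buffer
Reagents that add atoms: none
Why: Vinylogous deprotonation of the C6 methyl group followed by a Weinreb ketone synthesis should work because such trienolates react at the terminal carbon, as the anions of 4-methoxy-6-methylpyran-2-one and the dianion of acetoacetate do, and because the chelated adduct 9 releases the ketone only on quench, which excludes over-addition and premature cyclization.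

Step 6
Reactants: 10 methyl (2Z,4E)-2-(benzyloxy)-7-(3,4-dimethoxyphenyl)-3,5-dimethoxy-7-oxohepta-2,4-dienoate
Product: 12 [3-(benzyloxy)-2-hydroxy-4,6-dimethoxyphenyl](3,4-dimethoxyphenyl)methanone, via 6-aroylcyclohexa-2,4-dienone 11 (not isolated)
Conditions: NaOMe (3 equiv), MeOH, 65 °C, 0.02 M; then 1 M HCl, 0 °C
Reagents that add atoms: none
Why: Methoxide removes a proton from C6 (chain C1–C7 of 10 become C8a, C8, C7, C6, C5, C4a, C4 of the coumarin), the delocalized enolate adds through C6 to the C1 ester carbonyl, methoxide leaves, and dienone 11 enolizes at once to the phenoxide, which makes the sequence irreversible. The closest known reaction type is the Dieckmann (intramolecular Claisen) condensation by which poly-β-carbonyl esters are folded into acylphloroglucinols. Ring A closes in the 6-(enolexo)-exo-trig mode with formation of the C4a–C8a bond, and no stereocentre is created. The step needs carbon rather than oxygen acylation, the Claisen rather than an aldol mode, and a cisoid chain. The substrate secures the first two: C6 is the only acidic carbon, the ester is the only acyl donor within reach, C7 is tied up as the enolate and C2 bears no hydrogen, so no aldol path to an arene exists. The 2Z,4E geometry is reached because methoxide adds reversibly to C3 and C5 and the enol ether bonds lose double-bond character in the anion, so every isomer drains through the one that cyclizes, and the masked oxygens emerge as 4-OMe, 6-OMe and 3-OBn with the new hydroxyl as the only free phenol.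

Step 7
Reactants: 12 [3-(benzyloxy)-2-hydroxy-4,6-dimethoxyphenyl](3,4-dimethoxyphenyl)methanone
Product: 14 8-(benzyloxy)-4-(3,4-dimethoxyphenyl)-5,7-dimethoxy-2H-chromen-2-one, via aryl (triphenylphosphoranylidene)acetate 13 (not isolated)
Conditions: Ph3P=C=C=O (1.3 equiv), toluene, 110 °C
Reagents that add atoms: (triphenylphosphoranylidene)ketene, O=C=C=P(c1ccccc1)(c1ccccc1)c1ccccc1
Why: The phenol adds across the cumulated ylide to give the ester-stabilized phosphorane 13, whose intramolecular Wittig reaction with the neighbouring diaryl ketone closes the pyranone ring and forms C3=C4, as in the known ketenylidene ylide annulation of 2-hydroxyaryl ketones to coumarins.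

Step 8
Reactants: 14 8-(benzyloxy)-4-(3,4-dimethoxyphenyl)-5,7-dimethoxy-2H-chromen-2-one
Product: 15 8-hydroxy-4-(3,4-dimethoxyphenyl)-5,7-dimethoxy-2H-chromen-2-one (8-hydroxy-5,7,3',4'-tetramethoxy-4-phenylcoumarin)
Conditions: H2 (1 atm), Pd/C (10 wt % Pd), EtOAc, rt, stopped after one equivalent of H2
Reagents that add atoms: none
Why: Hydrogenolysis of the aryl benzyl ether over palladium on carbon should be faster than saturation of the trisubstituted, aryl-conjugated C3=C4 bond, and the methyl ethers and the lactone are inert.

Compound list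
1 | methyl (E)-3-methoxybut-2-enoate | CO/C(C)=C/C(=O)OC | starting material
2 | (E)-3-methoxybut-2-enoic acid | CO/C(C)=C/C(=O)O | intermediate
3 | methyl 2-(benzyloxy)acetate | COC(=O)COCc1ccccc1 | starting material
4 | (E)-3-methoxybut-2-enoyl chloride | CO/C(C)=C/C(=O)Cl | intermediate
5 | methyl (4E)-2-(benzyloxy)-5-methoxy-3-oxohex-4-enoate (racemic at C2) | COC(=O)C(OCc1ccccc1)C(=O)/C=C(C)/OC | intermediate
6 | methyl (2Z,4E)-2-(benzyloxy)-3,5-dimethoxyhexa-2,4-dienoate | COC(=O)/C(OCc1ccccc1)=C(OC)\C=C(OC)/C | intermediate
7 | 3,4-dimethoxybenzoyl chloride | COc1ccc(C(Cl)=O)cc1OC | starting material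
8 | N,3,4-trimethoxy-N-methylbenzamide | CON(C)C(=O)c1ccc(OC)c(OC)c1 | intermediate
9 | lithium salt of methyl (2Z,4E)-2-(benzyloxy)-7-(3,4-dimethoxyphenyl)-3,5-dimethoxy-7-[methoxy(methyl)amino]-7-oxidohepta-2,4-dienoate (tetrahedral adduct, racemic at C7) | [Li+].COC(=O)/C(OCc1ccccc1)=C(OC)\C=C(OC)/CC([O-])(N(C)OC)c1ccc(OC)c(OC)c1 | intermediate
10 | methyl (2Z,4E)-2-(benzyloxy)-7-(3,4-dimethoxyphenyl)-3,5-dimethoxy-7-oxohepta-2,4-dienoate | COC(=O)/C(OCc1ccccc1)=C(OC)\C=C(OC)/CC(=O)c1ccc(OC)c(OC)c1 | intermediate
11 | 2-(benzyloxy)-6-(3,4-dimethoxybenzoyl)-3,5-dimethoxycyclohexa-2,4-dien-1-one (racemic at C6) | COC1=CC(OC)=C(OCc2ccccc2)C(=O)C1C(=O)c1ccc(OC)c(OC)c1 | intermediate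
12 | [3-(benzyloxy)-2-hydroxy-4,6-dimethoxyphenyl](3,4-dimethoxyphenyl)methanone | COc1ccc(C(=O)c2c(OC)cc(OC)c(OCc3ccccc3)c2O)cc1OC | intermediate
13 | 2-(benzyloxy)-6-(3,4-dimethoxybenzoyl)-3,5-dimethoxyphenyl 2-(triphenylphosphoranylidene)acetate | COc1ccc(C(=O)c2c(OC)cc(OC)c(OCc3ccccc3)c2OC(=O)C=P(c2ccccc2)(c2ccccc2)c2ccccc2)cc1OC | intermediate
14 | 8-(benzyloxy)-4-(3,4-dimethoxyphenyl)-5,7-dimethoxy-2H-chromen-2-one | COc1ccc(-c2cc(=O)oc3c(OCc4ccccc4)c(OC)cc(OC)c23)cc1OC | intermediate
15 | 8-hydroxy-4-(3,4-dimethoxyphenyl)-5,7-dimethoxy-2H-chromen-2-one | COc1ccc(-c2cc(=O)oc3c(O)c(OC)cc(OC)c23)cc1OC | target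

Total step count: 8. Longest linear sequence: 7 steps (steps 1, 2, 3, 5, 6, 7, 8); step 4 is a one-step side branch.

Steps most likely to fail

Step 6. The enolate may be diverted before carbon attack on the electron-rich ester takes place. Possible diversions are oxygen attack at C3 with loss of methoxide, intermolecular condensation, or a C2=C3 enol ether that does not isomerize into the cyclization geometry. The fallback sets out from 5 and returns at 12, keeping the same ring closure but leaving C3 as a ketone so that the C2–C3 bond rotates freely. The dianion of 5 (LiN(iPr)2, 2.2 equiv, THF, −78 to −20 °C) would be acylated at its terminal methyl carbon with 8 to give methyl (4E)-2-(benzyloxy)-7-(3,4-dimethoxyphenyl)-5-methoxy-3,7-dioxohept-4-enoate F1. Claisen cyclization of this partly masked chain with Mg(OMe)2 in MeOH at 65 °C should give [3-(benzyloxy)-2,4-dihydroxy-6-methoxyphenyl](3,4-dimethoxyphenyl)methanone F2; the aldol mode again cannot aromatize because C2 carries the benzyloxy group. The 4-hydroxyl of F2 is not hydrogen-bonded to the ketone and is the more acidic one, so Me2SO4 (1.05 equiv) and K2CO3 in acetone should methylate it alone and give 12.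

Step 5. Addition of the trienolate to the electron-rich amide may be slow, so that proton transfer or attack through C4 or C2 competes. The fallback sets out from 6 and returns at 10 by a two-stage aldol–oxidation route with a far more electrophilic partner. The lithium trienolate of 6 (LiN(iPr)2, THF, −78 °C) would be added to 3,4-dimethoxybenzaldehyde in a terminal vinylogous aldol addition to give methyl (2Z,4E)-2-(benzyloxy)-7-(3,4-dimethoxyphenyl)-7-hydroxy-3,5-dimethoxyhepta-2,4-dienoate F3 (racemic). Oxidation of this secondary benzylic alcohol with Dess–Martin periodinane buffered with NaHCO3 in CH2Cl2 should give 10.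

Step 3. Methylation may take place on carbon (C2) instead of oxygen, or the base may also deprotonate the C6 methyl group. The fallback sets out from 5 and returns at 6 with the polarity reversed: the methoxy oxygen is delivered by methanol to the carbonyl carbon, so C-methylation is impossible. Compound 5 would be heated with trimethyl orthoformate and catalytic p-toluenesulfonic acid in MeOH at 50 °C, the standard acid-catalysed ketalization–elimination of β-keto esters, which under thermodynamic control should give the conjugated dienoate 6; no new compound is isolated on the way (F0).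

Further compounds
F1 | step 6 | methyl (4E)-2-(benzyloxy)-7-(3,4-dimethoxyphenyl)-5-methoxy-3,7-dioxohept-4-enoate | COC(=O)C(OCc1ccccc1)C(=O)/C=C(/OC)CC(=O)c1ccc(OC)c(OC)c1
F2 | step 6 | [3-(benzyloxy)-2,4-dihydroxy-6-methoxyphenyl](3,4-dimethoxyphenyl)methanone | COc1ccc(C(=O)c2c(OC)cc(O)c(OCc3ccccc3)c2O)cc1OC
F3 | step 5 | methyl (2Z,4E)-2-(benzyloxy)-7-(3,4-dimethoxyphenyl)-7-hydroxy-3,5-dimethoxyhepta-2,4-dienoate | COC(=O)/C(OCc1ccccc1)=C(OC)\C=C(OC)/CC(O)c1ccc(OC)c(OC)c1
F0 | step 3 | none | none
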